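## The problem

CNP0173380.0 (22) is a 20-membered cyclophane built from two arenes. Ring A is a 5-alkylresorcinol (hydroxyl on C1, ether oxygen on C3, chain on C5). Ring B is a 6-alkylbenzene-1,2,4-triol (ether oxygen on C1', hydroxyls on C2' and C4', chain on C6'). The rings are joined twice: through the C3–O–C1' diaryl ether and through an unbranched chain of fourteen methylene groups. The molecule has no stereocenter, so nothing has to be set and nothing can serve as a control element; the task is one of regiochemistry and ring closure. Ring B is the demanding part: its C1' oxygen must be the only free oxygen when the ether is made, and C2' and C4' must be distinguishable from it. The saturated chain offers no functional group at which to cut, so the large ring has to be closed at the diaryl ether or at an arene–chain junction. The free triol ring B is electron-rich and easily oxidised to quinones, so all oxygens should travel masked and be released last under non-oxidising conditions. The feature that enables the key step is the sequence C1'(O)–C2'(O)–C3'(H)–C4'(O): it maps onto C4–C3–C2–C1 of a 4-alkoxy-3-methoxycyclobutenone, while C6' (with the chain) and C5'–H are the two carbons of a 1-alkylvinyl group on C4.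

## Retrosynthesis

**22 ⇒ 21.** The three O–H bonds at C1, C2' and C4' are traced back to O–CH3. Methyl ethers pass through organolithium chemistry, 110 °C and palladium catalysis, and BBr3 removes all three at once without an oxidant. 21 is no simpler in skeleton but is robust; the forward step only has to spare the diaryl ether.

**21 ⇒ 20.** The C3–O bond of the diaryl ether is cut, opening the macrocycle to the chain-linked chlorophenol 20. Cutting at C1'–O would need an electrophilic carbon at an electron-rich, doubly flanked position of ring B. Cutting inside the chain would need a functional group that must later be erased. 20 is an open chain between two simple arenes. The forward reaction must couple a hindered phenol with an unactivated aryl chloride intramolecularly, with C4' already capped so that C1'–OH is the only nucleophile. Chloride is chosen over bromide because the halogen must survive the Suzuki coupling of step 1 and the organolithium of step 6.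

**20 ⇒ 19 ⇒ 18.** Two protecting-group operations exchange which ring B oxygen is free. The C1' hydroxyl of 20 comes from the MOM ether 19, and the C4' methyl ether of 19 from the free phenol 18. No skeletal bond is cut. The forward steps need only an acetal that leaves under acid while aryl methyl ethers stay.

**18 ⇒ 15 (key disconnection).** The C4'–C5' bond is cut and ring B is unfolded, through dienone 17 and dienylketene 16, to the cyclobutenone 15. Building a 1,2,4-trioxygenated 6-alkylbenzene by aromatic substitution offers no dependable regiocontrol. Here every substituent is placed by connectivity, and the three oxygens arrive chemically distinct (OMOM, OMe, free OH). 15 holds ring B as a four-membered ring plus a vinyl group. The forward reaction needs only heat and the correct sense of ring opening.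

**15 ⇒ 14 ⇒ 9 + 12.** After removal of the MOM group (14), the bond between the quaternary carbinol carbon (future C1') and the alkenyl α-carbon (future C6') is cut. This is the convergent point: alkenyllithium 13, made from bromide 9, and the four-carbon dione 12. Protection is needed because a free hydroxyl would give an undifferentiated, air-sensitive hydroquinone. The forward addition must select the carbonyl next to the methoxy-bearing carbon of 12.

**12 ⇒ 10.** The C–H that becomes C3'–H is traced to one C–OMe of dimethyl squarate 10, through the hydride adduct 11. This is the simplest source of a cyclobutenedione with one alkoxy group and one hydrogen.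

**9 ⇒ 7 ⇒ 6 ⇒ 4 ⇒ 1 + 2.** The 2-bromoalkene is traced to the terminal alkyne 7 (Br and H across the triple bond). 7 is cut at the propargylic C–C bond to iodide 6 and acetylide. 6 comes from the terminal alkene 4, and 4 is cut at the arene–chain bond to the aryl bromide 2 and the C14 diene 1. Each cut removes two carbons or one functional group, all steps are chain-end operations, and the aryl chloride is a spectator throughout.

## Roads not taken

**Alternative 1:** The cut is the bond between the first and second chain carbons at ring A, made as a C=C bond by Ramberg–Bäcklund contraction of the 21-membered benzylic sulfone A2.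
- Forward key step: KOH/CCl4 in tert-butanol chlorinates the benzylic α-carbon, the episulfone closes and loses SO2 to give the styrenic macrocycle A1; hydrogenation of A1 would lead to 21.
- Merits: the large ring is closed beforehand by S-alkylation, one of the most dependable macrocyclisations. The diaryl ether can be made intermolecularly at the outset on small partners. The olefin geometry is irrelevant.
- Weak points: sulfide closure, oxidation, contraction and hydrogenation are all spent on one CH2–CH2 bond. The CCl4/KOH medium generates dichlorocarbene in the presence of an electron-rich styrene and a trialkoxyarene. Ring B, with its chain, aryloxy group and two methoxy groups, must still be assembled by classical aromatic chemistry.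
- Comparison: in the ring-closing event itself this road is probably the safer one, and the chosen plan has to answer with a demanding intramolecular C–O coupling in step 11. The chosen plan offers in return a ring B whose substituents are placed by construction, three distinct oxygens, and a chain built linearly without sulfur.

**Alternative 2:** Ring B would be made from open-chain carbon by a Michael–Dieckmann annulation of the aryloxymalonate enone A4.
- Forward key step: under NaOEt at high dilution the malonate carbon adds to the enone β-carbon (C1'–C6', which also closes the 20-membered ring). The methyl ketone enolate then acylates on one ester (C3'–C2'), giving dione A3. Hydrolysis, decarboxylation and dehydrogenation would follow.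
- Merits: cheap reagents, no transition metal, two rings in one operation, and an ether oxygen installed by simple O-alkylation.
- Weak points: the macrocyclisation rests on a reversible conjugate addition of a hindered, oxygen-bearing carbanion to a β-alkyl enone, where retro-addition and intermolecular addition compete. A3 is a diastereomer mixture whose stereocenters are all erased later. After decarboxylation the 4-aryloxycyclohexane-1,3-dione can aromatise without oxidant by loss of the ring A phenol across C1'–C6'; this gives a 5-alkylresorcinol and opens the macrocycle, and it competes with the required dehydrogenation.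
- Comparison: the path to A3 is shorter than the path to 18, which the chosen plan cannot match. The chosen plan reaches the aromatic oxidation level directly in step 8 with the C1' oxygen retained by design, and it separates ring B formation from macrocyclisation.

**Alternative 3:** No skeletal bond is cut; the C1–O and C4'–O bonds are introduced last on the dideoxy macrocycle A6.
- Forward key step: [Ir(OMe)(cod)]2, 4,4'-di-tert-butyl-2,2'-bipyridine and B2pin2 borylate both positions, and KHSO5 oxidises both C–B bonds in the same flask to give A5; BBr3 would convert A5 into 22.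
- Merits: the steric rule of the borylation fits the target. C1 is the only ring A position meta to both substituents, and C4' is the only ring B C–H flanked by two hydrogens. Two oxygens need not be carried or protected, and A6 is easier to assemble and to close than 20. In step count this road is likely the shorter one.
- Weak points: the key reaction must occur twice on the most valuable intermediate. On ring B the C3'–H next to the small methoxy group is only moderately shielded, so regioisomeric and mono-borylated products are to be expected, and isomeric macrocyclic phenols would be hard to separate. The oxidation exposes an electron-rich p-aryloxyphenol to a peroxide.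
- Comparison: the chosen plan is longer, which is conceded. Against that, step 6 fixes the oxygen pattern of ring B and step 8 delivers it, so no late regiochemical gamble is taken.

Key step: step 8

Assumption: the 20-membered ring is taken to be conformationally mobile, so the target has no stereogenic element; the single stereocenter of 11, 14 and 15 is used racemic and is erased in step 5 or step 8.

## Route

Step 1
Reactants: 1 tetradeca-1,13-diene; 2 1-bromo-3-chloro-5-methoxybenzene
Product: 4 1-chloro-3-methoxy-5-(tetradec-13-en-1-yl)benzene, via 9-(tetradec-13-en-1-yl)-9-borabicyclo[3.3.1]nonane 3 (not isolated)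
Conditions: 9-BBN (1.0 equiv), 1 (3 equiv), THF, 0 °C → rt; then 2 (0.9 equiv), Pd(dppf)Cl2 (3 mol %), 3 M aq K3PO4, DMF, 50 °C
Reagents that add atoms: none
Why: 9-BBN hydroborates one terminal alkene of the excess diene at the terminal carbon, and the B-alkyl Suzuki–Miyaura coupling of 3 under [1,1'-bis(diphenylphosphino)ferrocene]palladium dichloride takes place at the C–Br bond of 2, while the much slower C–Cl bond is kept for step 11. The excess of 1 keeps double hydroboration low and is recoverable.

Step 2
Reactants: 4 1-chloro-3-methoxy-5-(tetradec-13-en-1-yl)benzene
Product: 6 1-chloro-3-(14-iodotetradecyl)-5-methoxybenzene, via alkylzirconocene chloride 5 (not isolated)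
Conditions: Cp2Zr(H)Cl (1.3 equiv), THF, rt; then I2 (1.3 equiv), 0 °C
Reagents that add atoms: iodine, II
Why: Hydrozirconation places zirconium on the terminal carbon, and iodinolysis of the C–Zr bond of 5 gives the primary iodide (hydrozirconation–halogenation, an anti-Markovnikov hydroiodination). Aryl chloride and methyl ether are inert.

Step 3
Reactants: 6 1-chloro-3-(14-iodotetradecyl)-5-methoxybenzene
Product: 7 1-chloro-3-(hexadec-15-yn-1-yl)-5-methoxybenzene
Conditions: LiC≡CH·H2NCH2CH2NH2 (2 equiv), DMSO, 15 °C → rt
Reagents that add atoms: lithium acetylide–ethylenediamine complex, [Li+].[C-]#C.NCCN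
Why: SN2 alkylation of lithium acetylide by a primary iodide in DMSO is a standard two-carbon homologation to a terminal alkyne; the aryl chloride does not react.

Step 4
Reactants: 7 1-chloro-3-(hexadec-15-yn-1-yl)-5-methoxybenzene
Product: 9 1-(15-bromohexadec-15-en-1-yl)-3-chloro-5-methoxybenzene, via (Z)-2-bromoalkenyl-9-BBN adduct 8 (not isolated)
Conditions: 9-bromo-9-BBN (1.2 equiv), CH2Cl2, 0 °C; then AcOH, 0 °C → rt
Reagents that add atoms: 9-bromo-9-borabicyclo[3.3.1]nonane, BrB1C2CCCC1CCC2
Why: Haloboration adds B–Br syn across the terminal alkyne with bromine on the internal carbon, and protonolysis of the alkenyl C–B bond of 8 by acetic acid gives the 2-bromo-1-alkene. At 0 °C the alkyne should react much faster than the reagent can cleave the aryl methyl ether.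

Step 5
Reactants: 10 3,4-dimethoxycyclobut-3-ene-1,2-dione (dimethyl squarate)
Product: 12 3-methoxycyclobut-3-ene-1,2-dione, via 4-hydroxy-2,3-dimethoxycyclobut-2-en-1-one 11 (not isolated)
Conditions: LiAlH(OtBu)3 (1.05 equiv), THF, −78 → −20 °C; then 6 M aq HCl, CH2Cl2, rt
Reagents that add atoms: water (from the aqueous acid), O
Why: The bulky hydride adds once, 1,2, to a squarate carbonyl. Acid ionises the carbinol of 11 to an alkoxy-stabilised cyclobutenyl cation, which takes up water at the neighbouring carbon and loses methanol (the known reduction–hydrolysis route to alkyl semisquarates, applied here to the methyl ester).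

Step 6
Reactants: 9 1-(15-bromohexadec-15-en-1-yl)-3-chloro-5-methoxybenzene; 12 3-methoxycyclobut-3-ene-1,2-dione
Product: 14 rac-4-[16-(3-chloro-5-methoxyphenyl)hexadec-1-en-2-yl]-4-hydroxy-3-methoxycyclobut-2-en-1-one, via alkenyllithium 13 (not isolated)
Conditions: 9, t-BuLi (2.05 equiv), THF, −78 °C; cannulated into 12 (1.3 equiv), THF, −78 °C; aq NH4Cl, −78 °C
Reagents that add atoms: none
Why: Bromine–lithium exchange on the alkenyl bromide at −78 °C is faster than any reaction at the aryl chloride. Alkenyllithium 13 adds 1,2 to the ketone-like carbonyl next to the methoxy-bearing carbon of 12 and not to the other carbonyl, which is deactivated as a vinylogous ester (the established regiochemistry of organolithium addition to 3-alkoxycyclobutenediones). The new quaternary carbon forms racemic and becomes sp2 in step 8.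

Step 7
Reactants: 14 rac-4-[16-(3-chloro-5-methoxyphenyl)hexadec-1-en-2-yl]-4-hydroxy-3-methoxycyclobut-2-en-1-one
Product: 15 rac-4-[16-(3-chloro-5-methoxyphenyl)hexadec-1-en-2-yl]-3-methoxy-4-(methoxymethoxy)cyclobut-2-en-1-one
Conditions: MOMCl (4 equiv), iPr2NEt (6 equiv), Bu4NI (10 mol %), CH2Cl2, 0 °C → rt
Reagents that add atoms: chloromethyl methyl ether, COCCl
Why: O-Alkylation of the tertiary carbinol with the highly electrophilic MOMCl under a hindered amine base gives the acetal without attacking the base-sensitive cyclobutenone. MOM tolerates 110 °C and K2CO3 and is later removable beside methyl ethers.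

Step 8
Reactants: 15 rac-4-[16-(3-chloro-5-methoxyphenyl)hexadec-1-en-2-yl]-3-methoxy-4-(methoxymethoxy)cyclobut-2-en-1-one
Product: 18 3-[14-(3-chloro-5-methoxyphenyl)tetradecyl]-5-methoxy-4-(methoxymethoxy)phenol, via (Z)-dienylketene 16 (not isolated), via cyclohexa-2,4-dienone 17 (not isolated)
Conditions: toluene (0.01 M, degassed, argon), 110 °C
Reagents that add atoms: none
Why: Heating causes conrotatory 4π electrocyclic opening of the cyclobutenone by cleavage of the C1–C4 bond to give dienylketene 16. The ketene carbon then bonds to the terminal CH2 of the 1-alkylvinyl group in a thermal disrotatory 6π electrocyclisation, which closes the all-carbon six-membered ring as cyclohexa-2,4-dienone 17; enolisation of 17 gives aromatic ring B with the new C4'–C5' bond and a free C4' hydroxyl. The closest known reaction type is the thermal rearrangement of 4-alkenyl-4-alkoxycyclobutenones to hydroquinone mono-ethers, applied here to a 1-alkylvinyl group and an unsubstituted C2. The one selectivity needed is torquoselectivity: the C4 oxygen donor must rotate outward so that the alkenyl group lies cis to the ketene. The strong electronic preference of alkoxy donors for outward rotation secures this, and since ring opening is reversible a ketene of the wrong geometry can return to 15. Regiochemistry is not at issue, because the oxygen pattern was fixed in step 6 and only one alkene carbon can reach the ketene. No stereocenter is formed and the one of 15 is destroyed. The aryl chloride, methyl ethers and MOM acetal are thermally inert; dilution and exclusion of air and moisture suppress ketene dimerisation, hydration and oxidation of the phenol.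

Step 9
Reactants: 18 3-[14-(3-chloro-5-methoxyphenyl)tetradecyl]-5-methoxy-4-(methoxymethoxy)phenol
Product: 19 1-chloro-3-{14-[3,5-dimethoxy-2-(methoxymethoxy)phenyl]tetradecyl}-5-methoxybenzene
Conditions: MeI (3 equiv), K2CO3 (3 equiv), acetone, 50 °C
Reagents that add atoms: iodomethane, CI
Why: Williamson methylation of the only free phenol caps the C4' oxygen, so that after step 10 the C1' hydroxyl is the sole nucleophile for ring closure.

Step 10
Reactants: 19 1-chloro-3-{14-[3,5-dimethoxy-2-(methoxymethoxy)phenyl]tetradecyl}-5-methoxybenzene
Product: 20 2-[14-(3-chloro-5-methoxyphenyl)tetradecyl]-4,6-dimethoxyphenol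
Conditions: conc. HCl (cat.), MeOH/THF, 45 °C
Reagents that add atoms: none
Why: Acid-catalysed transacetalisation in methanol cleaves the aryl MOM ether, while the aryl methyl ethers and the aryl chloride are untouched; this frees the C1' hydroxyl alone.

Step 11
Reactants: 20 2-[14-(3-chloro-5-methoxyphenyl)tetradecyl]-4,6-dimethoxyphenol
Product: 21 macrocyclic diaryl ether (tri-O-methyl ether of the target; 20-membered ring closed through C3–O–C1')
Conditions: Pd(OAc)2 (10 mol %), 2-di-tert-butylphosphino-2',4',6'-triisopropylbiphenyl (15 mol %), K3PO4 (3 equiv), toluene, 100 °C; 20 added slowly to 0.002 M final concentration, argon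
Reagents that add atoms: none
Why: Buchwald–Hartwig-type diaryl ether formation: zerovalent palladium carrying the bulky biarylphosphine inserts into the aryl C–Cl bond, phosphate generates the phenoxide, and C–O reductive elimination closes the strain-free 20-membered ring. The coupling is established intermolecularly for ortho-substituted phenols with unactivated aryl chlorides; slow addition into dilute solution favours the intramolecular path.

Step 12
Reactants: 21 macrocyclic diaryl ether (tri-O-methyl ether of the target)
Product: 22 CNP0173380.0 (macrocyclic triphenol; hydroxyls on C1, C2' and C4')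
Conditions: BBr3 (8 equiv), CH2Cl2, −78 °C → rt; then H2O, 0 °C, argon
Reagents that add atoms: none
Why: BBr3 cleaves all three aryl methyl ethers through aryloxyborane formation and bromide attack on methyl, leaving the diaryl ether and the saturated chain intact. A non-oxidising work-up under argon protects the electron-rich ring B.

## Compound list

1 | tetradeca-1,13-diene | C=CCCCCCCCCCCCC=C | starting material
2 | 1-bromo-3-chloro-5-methoxybenzene | COc1cc(Cl)cc(Br)c1 | starting material
3 | 9-(tetradec-13-en-1-yl)-9-borabicyclo[3.3.1]nonane (formed in situ) | C=CCCCCCCCCCCCCB1C2CCCC1CCC2 | intermediate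
4 | 1-chloro-3-methoxy-5-(tetradec-13-en-1-yl)benzene | COc1cc(Cl)cc(CCCCCCCCCCCCC=C)c1 | intermediate
5 | chlorobis(cyclopentadienyl)[14-(3-chloro-5-methoxyphenyl)tetradecyl]zirconium (formed in situ) | COc1cc(Cl)cc(CCCCCCCCCCCCCC[Zr](Cl)(C2C=CC=C2)C2C=CC=C2)c1 | intermediate
6 | 1-chloro-3-(14-iodotetradecyl)-5-methoxybenzene | COc1cc(Cl)cc(CCCCCCCCCCCCCCI)c1 | intermediate
7 | 1-chloro-3-(hexadec-15-yn-1-yl)-5-methoxybenzene | COc1cc(Cl)cc(CCCCCCCCCCCCCCC#C)c1 | intermediate
8 | 9-[(Z)-2-bromo-16-(3-chloro-5-methoxyphenyl)hexadec-1-en-1-yl]-9-borabicyclo[3.3.1]nonane (formed in situ) | COc1cc(Cl)cc(CCCCCCCCCCCCCC/C(Br)=C/B2C3CCCC2CCC3)c1 | intermediate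
9 | 1-(15-bromohexadec-15-en-1-yl)-3-chloro-5-methoxybenzene | COc1cc(Cl)cc(CCCCCCCCCCCCCCC(Br)=C)c1 | intermediate
10 | 3,4-dimethoxycyclobut-3-ene-1,2-dione (dimethyl squarate) | COC1=C(OC)C(=O)C1=O | starting material
11 | rac-4-hydroxy-2,3-dimethoxycyclobut-2-en-1-one (crude, not purified) | COC1=C(OC)C(=O)C1O | intermediate
12 | 3-methoxycyclobut-3-ene-1,2-dione | COC1=CC(=O)C1=O | intermediate
13 | [16-(3-chloro-5-methoxyphenyl)hexadec-1-en-2-yl]lithium (formed in situ) | COc1cc(Cl)cc(CCCCCCCCCCCCCCC([Li])=C)c1 | intermediate
14 | rac-4-[16-(3-chloro-5-methoxyphenyl)hexadec-1-en-2-yl]-4-hydroxy-3-methoxycyclobut-2-en-1-one | COc1cc(Cl)cc(CCCCCCCCCCCCCCC(=C)C2(O)C(OC)=CC2=O)c1 | intermediate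
15 | rac-4-[16-(3-chloro-5-methoxyphenyl)hexadec-1-en-2-yl]-3-methoxy-4-(methoxymethoxy)cyclobut-2-en-1-one | COc1cc(Cl)cc(CCCCCCCCCCCCCCC(=C)C2(OCOC)C(OC)=CC2=O)c1 | intermediate
16 | (3Z)-5-[14-(3-chloro-5-methoxyphenyl)tetradecyl]-3-methoxy-4-(methoxymethoxy)hexa-1,3,5-trien-1-one (formed in situ) | O=C=C/C(OC)=C(OCOC)\C(=C)CCCCCCCCCCCCCCc1cc(Cl)cc(OC)c1 | intermediate
17 | 5-[14-(3-chloro-5-methoxyphenyl)tetradecyl]-3-methoxy-4-(methoxymethoxy)cyclohexa-2,4-dien-1-one (formed in situ) | O=C1C=C(OC)C(OCOC)=C(CCCCCCCCCCCCCCc2cc(Cl)cc(OC)c2)C1 | intermediate
18 | 3-[14-(3-chloro-5-methoxyphenyl)tetradecyl]-5-methoxy-4-(methoxymethoxy)phenol | COc1cc(Cl)cc(CCCCCCCCCCCCCCc2cc(O)cc(OC)c2OCOC)c1 | intermediate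
19 | 1-chloro-3-{14-[3,5-dimethoxy-2-(methoxymethoxy)phenyl]tetradecyl}-5-methoxybenzene | COc1cc(Cl)cc(CCCCCCCCCCCCCCc2cc(OC)cc(OC)c2OCOC)c1 | intermediate
20 | 2-[14-(3-chloro-5-methoxyphenyl)tetradecyl]-4,6-dimethoxyphenol | COc1cc(Cl)cc(CCCCCCCCCCCCCCc2cc(OC)cc(OC)c2O)c1 | intermediate
21 | macrocyclic diaryl ether, tri-O-methyl ether of the target (OMe on C1, C2' and C4') | COc1cc2cc(c1)Oc1c(OC)cc(OC)cc1CCCCCCCCCCCCCC2 | intermediate
22 | CNP0173380.0 | Oc1cc2cc(c1)Oc1c(O)cc(O)cc1CCCCCCCCCCCCCC2 | target

## Step count and least certain steps

Total: 12 steps. Longest linear sequence: 11 steps (1–4, then 6–12); step 5 is a one-step branch that joins at step 6.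

**Step 8 (key step).** The dienylketene 16 may be diverted before 6π closure: by ring opening in the unproductive sense (acetal oxygen inward), by dimerisation at its unhindered C2-unsubstituted terminus, or by capture by traces of water. It is the most reactive species on the path. Fallback (ring B is then bought as an arene and not built): it sets out from 4 and returns at 19.
- 5-Bromovanillin (3-bromo-4-hydroxy-5-methoxybenzaldehyde) F1 is protected with MOMCl/iPr2NEt to give 3-bromo-5-methoxy-4-(methoxymethoxy)benzaldehyde F2.
- Baeyer–Villiger oxidation of F2 with mCPBA/NaHCO3 gives 3-bromo-5-methoxy-4-(methoxymethoxy)phenyl formate F3, which K2CO3/MeOH cleaves to 3-bromo-5-methoxy-4-(methoxymethoxy)phenol F4.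
- MeI/K2CO3 converts F4 into 1-bromo-3,5-dimethoxy-2-(methoxymethoxy)benzene F5.
- Hydroboration of 4 with 9-BBN gives 9-[14-(3-chloro-5-methoxyphenyl)tetradecyl]-9-borabicyclo[3.3.1]nonane F6. B-alkyl Suzuki coupling of F6 with F5 (Pd(dppf)Cl2, K3PO4; the aryl bromide reacts in preference to the aryl chloride) gives 19, and steps 10–12 follow unchanged.

**Step 11.** Intermolecular C–O coupling (oligomerisation) and hydrodechlorination may overtake ring closure. Reductive elimination from the palladium phenoxide of a doubly ortho-substituted, electron-rich phenol is slow, and the ring-closing use of this coupling at large ring size is far less documented than the intermolecular one. Fallback (copper-mediated oxidative coupling of a boronic acid in place of palladium-catalysed coupling of the chloride): it sets out from 19 and returns at 21.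
- Borylation of the aryl chloride of 19 with tetrahydroxydiboron (Pd(OAc)2, 2-dicyclohexylphosphino-2',4',6'-triisopropylbiphenyl, KOAc, EtOH, 80 °C) gives {3-[14-(3,5-dimethoxy-2-(methoxymethoxy)phenyl)tetradecyl]-5-methoxyphenyl}boronic acid F7.
- HCl/MeOH removes the acetal to give {3-[14-(2-hydroxy-3,5-dimethoxyphenyl)tetradecyl]-5-methoxyphenyl}boronic acid F8.
- Chan–Evans–Lam macrocyclisation of F8 (Cu(OAc)2, Et3N, 4 Å molecular sieves, CH2Cl2, air, high dilution), a coupling with precedent for macrocyclic diaryl ethers, gives 21.

**Step 6.** tert-Butyllithium may metalate the chloroanisole ring (deprotonation between Cl and OMe, then benzyne formation), and residual tert-butyllithium may attack 12, because the exchange needs two equivalents of a very strong base beside an aryl chloride. Fallback (direct magnesium insertion in place of halogen–lithium exchange): it sets out from 9 and returns at 14. Magnesium turnings (activated with 1,2-dibromoethane) in THF insert into the C–Br bond of 9 to give bromo[16-(3-chloro-5-methoxyphenyl)hexadec-1-en-2-yl]magnesium F9; aryl chlorides are inert to this. Addition of F9 to 12 at −78 °C and an NH4Cl quench give 14.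

**Step 7.** Acetalisation of the hindered tertiary carbinol may be slow. That would leave 14 exposed to amine base long enough for retro-aldol-type ring cleavage, or would carry unprotected material into step 8. Fallback (no protecting group on that oxygen; the two hydroxyls are told apart by sterics): it sets out from 14 and returns at 20. Heating 14 in degassed toluene at 110 °C should give, by the same ring-opening and ring-closing cascade with the hydroxyl rotating outward, 2-[14-(3-chloro-5-methoxyphenyl)tetradecyl]-6-methoxybenzene-1,4-diol F10. Methylation with one equivalent of MeI and K2CO3 under argon should take place at the C4' hydroxyl, which is flanked by two hydrogens, and not at the C1' hydroxyl between methoxy and chain; this gives 20 and bypasses steps 9 and 10.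

## Further compounds

F1 | step 8 | 5-bromovanillin (3-bromo-4-hydroxy-5-methoxybenzaldehyde, commercial) | COc1cc(C=O)cc(Br)c1O
F2 | step 8 | 3-bromo-5-methoxy-4-(methoxymethoxy)benzaldehyde | COCOc1c(Br)cc(C=O)cc1OC
F3 | step 8 | 3-bromo-5-methoxy-4-(methoxymethoxy)phenyl formate | COCOc1c(Br)cc(OC=O)cc1OC
F4 | step 8 | 3-bromo-5-methoxy-4-(methoxymethoxy)phenol | COCOc1c(Br)cc(O)cc1OC
F5 | step 8 | 1-bromo-3,5-dimethoxy-2-(methoxymethoxy)benzene | COCOc1c(Br)cc(OC)cc1OC
F6 | step 8 | 9-[14-(3-chloro-5-methoxyphenyl)tetradecyl]-9-borabicyclo[3.3.1]nonane | COc1cc(Cl)cc(CCCCCCCCCCCCCCB2C3CCCC2CCC3)c1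
F7 | step 11 | {3-[14-(3,5-dimethoxy-2-(methoxymethoxy)phenyl)tetradecyl]-5-methoxyphenyl}boronic acid | COc1cc(B(O)O)cc(CCCCCCCCCCCCCCc2cc(OC)cc(OC)c2OCOC)c1
F8 | step 11 | {3-[14-(2-hydroxy-3,5-dimethoxyphenyl)tetradecyl]-5-methoxyphenyl}boronic acid | COc1cc(B(O)O)cc(CCCCCCCCCCCCCCc2cc(OC)cc(OC)c2O)c1
F9 | step 6 | bromo[16-(3-chloro-5-methoxyphenyl)hexadec-1-en-2-yl]magnesium | COc1cc(Cl)cc(CCCCCCCCCCCCCCC([Mg]Br)=C)c1
F10 | step 7 | 2-[14-(3-chloro-5-methoxyphenyl)tetradecyl]-6-methoxybenzene-1,4-diol | COc1cc(Cl)cc(CCCCCCCCCCCCCCc2cc(O)cc(OC)c2O)c1
A1 | alternative 1 | (E)-styrenic 20-membered macrocycle, trimethyl ether | COc1cc(/C=C/CCCCCCCCCCCCc2cc(OC)cc(OC)c2O3)cc3c1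
A2 | alternative 1 | 21-membered benzylic sulfone macrocycle, trimethyl ether | COc1cc(CS(=O)(=O)CCCCCCCCCCCCCc2cc(OC)cc(OC)c2O3)cc3c1
A3 | alternative 2 | macrocyclic 4-aryloxy-4-ethoxycarbonyl-5-alkylcyclohexane-1,3-dione (diastereomer mixture) | COc1cc2cc(c1)OC1(C(=O)OCC)C(=O)CC(=O)CC1CCCCCCCCCCCCCC2
A4 | alternative 2 | diethyl 2-{3-methoxy-5-[(E)-17-oxooctadec-15-en-1-yl]phenoxy}malonate | CCOC(=O)C(Oc1cc(OC)cc(CCCCCCCCCCCCCC/C=C/C(C)=O)c1)C(=O)OCC
A5 | alternative 3 | C2' mono-methyl ether of the target | COc1cc(O)cc2CCCCCCCCCCCCCCc3cc(O)cc(c3)Oc12
A6 | alternative 3 | dideoxy macrocycle lacking the C1 and C4' oxygens, C2' methyl ether | COc1cccc2CCCCCCCCCCCCCCc3cccc(c3)Oc12
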